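**Retrosynthetic overview**
- The CH2 bridge is made last: Mannich aminomethylation of a 4-hydroxypyranone, then Michael addition of C7 of a dihydrobenzofuran acylphloroglucinol to the derived 3-methylidene-pyrandione.
- Pyranone ring (own branch, made first): dianion Claisen acylation of ethyl 3-oxopentanoate, then lactonisation.
- Dihydrofuran ring (last ring closed): Mitsunobu closure of the para oxygen onto an (S)-allylic carbinol, with inversion to R.
- Carbinol: Nozaki–Hiyama–Kishi union of an arylacetaldehyde with the enol triflate of 6-methylhept-5-en-2-one, then Sharpless kinetic resolution.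
- Arylacetaldehyde: 2,4,6-trihydroxyacetophenone (benzene ring bought) by 4-O-allylation, aromatic Claisen rearrangement and alkene cleavage.

Assumption: the stereocentre of the target is R as read from the SMILES, and commercial 2,4,6-trihydroxyacetophenone monohydrate is dried before use.

**Route**

Step 1
Reactants: 1 ethyl 3-oxopentanoate; 2 N-methoxy-N-methylpropanamide
Product: 4 ethyl 4-methyl-3,5-dioxoheptanoate, via sodium lithium dianion 3 (not isolated)
Conditions: NaH (1.1 equiv), THF, 0 °C; n-BuLi (1.05 equiv), 0 °C; then 2, 0 °C to rt; aq. HCl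
Reagents that add atoms: none
Why: Huckin–Weiler dianion chemistry, a crossed Claisen-type acylation in which the more reactive terminal carbanion attacks the Weinreb amide and the chelated tetrahedral adduct prevents over-addition and proton quench.

Step 2
Reactants: 4 ethyl 4-methyl-3,5-dioxoheptanoate
Product: 5 6-ethyl-4-hydroxy-5-methyl-2H-pyran-2-one
Conditions: DBU (1.0 equiv), toluene, reflux; aq. HCl
Reagents that add atoms: none
Why: Base-promoted enol lactonisation (intramolecular transesterification of the C5 enol onto the ethyl ester) gives the aromatic 4-hydroxy-2-pyranone.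

Step 3
Reactants: 6 2,4,6-trihydroxyacetophenone; 7 allyl bromide
Product: 8 1-[2,6-dihydroxy-4-(prop-2-en-1-yloxy)phenyl]ethan-1-one
Conditions: K2CO3 (1.05 equiv), 7 (1.0 equiv), acetone, reflux
Reagents that add atoms: none
Why: Williamson etherification in which the 4-OH, para to the acetyl and not held in the hydrogen bond to the carbonyl, is the most acidic phenol and is alkylated first.

Step 4
Reactants: 8 1-[2,6-dihydroxy-4-(prop-2-en-1-yloxy)phenyl]ethan-1-one
Product: 9 1-[2,6-bis(methoxymethoxy)-4-(prop-2-en-1-yloxy)phenyl]ethan-1-one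
Conditions: NaH (2.3 equiv), MOMCl (2.5 equiv), DMF, 0 °C to rt
Reagents that add atoms: chloromethyl methyl ether (MOMCl), COCCl
Why: O-alkylation of the bis-phenoxide (Williamson-type acetal formation), NaH being strong enough to break the chelate so that both ortho hydroxyls are capped.

Step 5
Reactants: 9 1-[2,6-bis(methoxymethoxy)-4-(prop-2-en-1-yloxy)phenyl]ethan-1-one
Product: 10 1-[4-hydroxy-2,6-bis(methoxymethoxy)-3-(prop-2-en-1-yl)phenyl]ethan-1-one
Conditions: N,N-diethylaniline, 195 °C, sealed tube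
Reagents that add atoms: none
Why: Aromatic Claisen rearrangement; the two ortho positions are equivalent, so one C-allyl phenol forms and the oxygen set free is the para oxygen needed for the later ring closure.

Step 6
Reactants: 10 1-[4-hydroxy-2,6-bis(methoxymethoxy)-3-(prop-2-en-1-yl)phenyl]ethan-1-one
Product: 11 1-[4-(tert-butyldimethylsilyloxy)-2,6-bis(methoxymethoxy)-3-(prop-2-en-1-yl)phenyl]ethan-1-one
Conditions: TBSCl (1.2 equiv), imidazole (2.5 equiv), DMF, rt
Reagents that add atoms: tert-butyldimethylsilyl chloride (TBSCl), CC(C)(C)[Si](C)(C)Cl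
Why: Standard imidazole-promoted silylation of the only free phenol, which stops the later arylacetaldehyde from closing to a lactol.

Step 7
Reactants: 11 1-[4-(tert-butyldimethylsilyloxy)-2,6-bis(methoxymethoxy)-3-(prop-2-en-1-yl)phenyl]ethan-1-one
Product: 13 2-[3-acetyl-6-(tert-butyldimethylsilyloxy)-2,4-bis(methoxymethoxy)phenyl]acetaldehyde, via vicinal diol 12 (not isolated)
Conditions: OsO4 (0.02 equiv), NaIO4 (4 equiv), 2,6-lutidine (2 equiv), 1,4-dioxane/H2O 3:1, rt; used crude
Reagents that add atoms: osmium tetroxide OsO4, O=[Os](=O)(=O)=O; sodium periodate NaIO4, [Na+].[O-]I(=O)(=O)=O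
Why: Lemieux–Johnson oxidation, in which OsO4 dihydroxylates the only alkene and NaIO4 cleaves the diol in the same pot while 2,6-lutidine suppresses over-oxidation.

Step 8
Reactants: 14 6-methylhept-5-en-2-one
Product: 16 6-methylhepta-1,5-dien-2-yl trifluoromethanesulfonate, via lithium enolate 15 (not isolated)
Conditions: LiN(iPr)2 (1.1 equiv), THF, −78 °C; PhNTf2 (1.05 equiv), −78 °C to 0 °C; aq. NH4Cl
Reagents that add atoms: N-phenylbis(trifluoromethanesulfonimide) (PhNTf2), O=S(=O)(N(c1ccccc1)S(=O)(=O)C(F)(F)F)C(F)(F)F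
Why: Kinetic enolisation at the methyl group followed by O-sulfonylation of the less substituted enolate gives the terminal enol triflate.

Step 9
Reactants: 13 2-[3-acetyl-6-(tert-butyldimethylsilyloxy)-2,4-bis(methoxymethoxy)phenyl]acetaldehyde; 16 6-methylhepta-1,5-dien-2-yl trifluoromethanesulfonate
Product: 17 rac-1-[4-(tert-butyldimethylsilyloxy)-3-(2-hydroxy-7-methyl-3-methylideneoct-6-en-1-yl)-2,6-bis(methoxymethoxy)phenyl]ethan-1-one
Conditions: CrCl2 (4 equiv), NiCl2 (0.02 equiv), 16 (1.5 equiv), DMF, rt; aq. work-up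
Reagents that add atoms: none
Why: Nozaki–Hiyama–Kishi reaction, in which the nickel-activated triflate is passed to chromium and the weakly basic alkenylchromium species adds only to the aldehyde, sparing the hindered aryl ketone and the enolisable α-position; the new carbinol is racemic.

Step 10
Reactants: 17 rac-1-[4-(tert-butyldimethylsilyloxy)-3-(2-hydroxy-7-methyl-3-methylideneoct-6-en-1-yl)-2,6-bis(methoxymethoxy)phenyl]ethan-1-one
Product: 18 1-{4-(tert-butyldimethylsilyloxy)-3-[(2S)-2-hydroxy-7-methyl-3-methylideneoct-6-en-1-yl]-2,6-bis(methoxymethoxy)phenyl}ethan-1-one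
Conditions: Ti(OiPr)4 (0.2 equiv), D-(−)-diisopropyl tartrate (0.3 equiv), t-BuOOH (0.6 equiv, in decane), 4 Å sieves, CH2Cl2, −20 °C; stopped at about 55–60% conversion
Reagents that add atoms: none
Why: Sharpless kinetic resolution; with the D-(−)-tartrate the (R)-carbinol is epoxidised much faster, so the recovered alcohol (at most 50%) is the (S)-enantiomer in high ee, and this sets the only stereocentre.

Step 11
Reactants: 18 1-{4-(tert-butyldimethylsilyloxy)-3-[(2S)-2-hydroxy-7-methyl-3-methylideneoct-6-en-1-yl]-2,6-bis(methoxymethoxy)phenyl}ethan-1-one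
Product: 19 1-{4-hydroxy-3-[(2S)-2-hydroxy-7-methyl-3-methylideneoct-6-en-1-yl]-2,6-bis(methoxymethoxy)phenyl}ethan-1-one
Conditions: Bu4NF (1.1 equiv), THF, 0 °C, 15 min; aq. NH4Cl
Reagents that add atoms: none
Why: Fluoride-mediated desilylation cleaves the aryl silyl ether selectively, leaving the MOM acetals and the carbinol untouched.

Step 12
Reactants: 19 1-{4-hydroxy-3-[(2S)-2-hydroxy-7-methyl-3-methylideneoct-6-en-1-yl]-2,6-bis(methoxymethoxy)phenyl}ethan-1-one
Product: 20 1-[(2R)-4,6-bis(methoxymethoxy)-2-(6-methylhepta-1,5-dien-2-yl)-2,3-dihydro-1-benzofuran-5-yl]ethan-1-one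
Conditions: PPh3 (1.5 equiv), DIAD (1.5 equiv), THF (0.01 M), 0 °C to rt
Reagents that add atoms: none
Why: Intramolecular Mitsunobu etherification, in which the acidic para-acyl phenol displaces the activated carbinol in a 5-exo-tet SN2 reaction with inversion (S to R) and the MOM groups on the two ortho oxygens enforce closure through the para oxygen.

Step 13
Reactants: 20 1-[(2R)-4,6-bis(methoxymethoxy)-2-(6-methylhepta-1,5-dien-2-yl)-2,3-dihydro-1-benzofuran-5-yl]ethan-1-one
Product: 21 1-[(2R)-4,6-dihydroxy-2-(6-methylhepta-1,5-dien-2-yl)-2,3-dihydro-1-benzofuran-5-yl]ethan-1-one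
Conditions: HCl (3 M aq., 5 equiv), MeOH, rt to 40 °C, followed by TLC
Reagents that add atoms: none
Why: Acid-catalysed acetal methanolysis; MOM ethers ortho to the ketone are chelation-activated and cleave in acid too dilute to ionise the allylic aryl ether or add to the alkenes, so the stereocentre is untouched.

Step 14
Reactants: 5 6-ethyl-4-hydroxy-5-methyl-2H-pyran-2-one; 21 1-[(2R)-4,6-dihydroxy-2-(6-methylhepta-1,5-dien-2-yl)-2,3-dihydro-1-benzofuran-5-yl]ethan-1-one; 22 N,N-dimethylmethaniminium iodide (Eschenmoser's salt)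
Product: 25 3-{[(2R)-5-acetyl-4,6-dihydroxy-2-(6-methylhepta-1,5-dien-2-yl)-2,3-dihydro-1-benzofuran-7-yl]methyl}-6-ethyl-4-hydroxy-5-methyl-2H-pyran-2-one, via Mannich base hydroiodide 23 (not isolated), via methylidene pyrandione 24 (not isolated)
Conditions: 5 (1.3 equiv), 22 (1.3 equiv), MeCN, rt, 1 h; then 21 (1.0 equiv), 60 °C
Reagents that add atoms: none
Why: Mannich reaction at C3 of the pyranone, loss of dimethylamine to the 3-methylidene-2,4-dione, and intermolecular Michael addition of the only free, doubly oxygen-flanked arene carbon (C7) of 21, followed by re-aromatisation; the stereocentre is remote and unaffected.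

**Compound list**

1 | ethyl 3-oxopentanoate | CCC(=O)CC(=O)OCC | starting material
2 | N-methoxy-N-methylpropanamide | CCC(=O)N(C)OC | starting material
3 | sodium lithium dianion of ethyl 3-oxopentanoate (not isolated) | CCOC(=O)[CH-]C(=O)[CH-]C.[Na+].[Li+] | intermediate
4 | ethyl 4-methyl-3,5-dioxoheptanoate (C4 enolisable, no fixed configuration) | CCOC(=O)CC(=O)C(C)C(=O)CC | intermediate
5 | 6-ethyl-4-hydroxy-5-methyl-2H-pyran-2-one | CCc1oc(=O)cc(O)c1C | intermediate
6 | 1-(2,4,6-trihydroxyphenyl)ethan-1-one | CC(=O)c1c(O)cc(O)cc1O | starting material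
7 | 3-bromoprop-1-ene (allyl bromide) | C=CCBr | starting material
8 | 1-[2,6-dihydroxy-4-(prop-2-en-1-yloxy)phenyl]ethan-1-one | CC(=O)c1c(O)cc(OCC=C)cc1O | intermediate
9 | 1-[2,6-bis(methoxymethoxy)-4-(prop-2-en-1-yloxy)phenyl]ethan-1-one | CC(=O)c1c(OCOC)cc(OCC=C)cc1OCOC | intermediate
10 | 1-[4-hydroxy-2,6-bis(methoxymethoxy)-3-(prop-2-en-1-yl)phenyl]ethan-1-one | CC(=O)c1c(OCOC)cc(O)c(CC=C)c1OCOC | intermediate
11 | 1-[4-(tert-butyldimethylsilyloxy)-2,6-bis(methoxymethoxy)-3-(prop-2-en-1-yl)phenyl]ethan-1-one | CC(=O)c1c(OCOC)cc(O[Si](C)(C)C(C)(C)C)c(CC=C)c1OCOC | intermediate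
12 | 1-[4-(tert-butyldimethylsilyloxy)-3-(2,3-dihydroxypropyl)-2,6-bis(methoxymethoxy)phenyl]ethan-1-one (racemic, not isolated) | CC(=O)c1c(OCOC)cc(O[Si](C)(C)C(C)(C)C)c(CC(O)CO)c1OCOC | intermediate
13 | 2-[3-acetyl-6-(tert-butyldimethylsilyloxy)-2,4-bis(methoxymethoxy)phenyl]acetaldehyde | CC(=O)c1c(OCOC)cc(O[Si](C)(C)C(C)(C)C)c(CC=O)c1OCOC | intermediate
14 | 6-methylhept-5-en-2-one | CC(=O)CCC=C(C)C | starting material
15 | lithium 6-methylhepta-1,5-dien-2-olate (not isolated) | [Li+].[O-]C(=C)CCC=C(C)C | intermediate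
16 | 6-methylhepta-1,5-dien-2-yl trifluoromethanesulfonate | C=C(OS(=O)(=O)C(F)(F)F)CCC=C(C)C | intermediate
17 | rac-1-[4-(tert-butyldimethylsilyloxy)-3-(2-hydroxy-7-methyl-3-methylideneoct-6-en-1-yl)-2,6-bis(methoxymethoxy)phenyl]ethan-1-one | CC(=O)c1c(OCOC)cc(O[Si](C)(C)C(C)(C)C)c(CC(O)C(=C)CCC=C(C)C)c1OCOC | intermediate
18 | 1-{4-(tert-butyldimethylsilyloxy)-3-[(2S)-2-hydroxy-7-methyl-3-methylideneoct-6-en-1-yl]-2,6-bis(methoxymethoxy)phenyl}ethan-1-one | CC(=O)c1c(OCOC)cc(O[Si](C)(C)C(C)(C)C)c(C[C@H](O)C(=C)CCC=C(C)C)c1OCOC | intermediate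
19 | 1-{4-hydroxy-3-[(2S)-2-hydroxy-7-methyl-3-methylideneoct-6-en-1-yl]-2,6-bis(methoxymethoxy)phenyl}ethan-1-one | CC(=O)c1c(OCOC)cc(O)c(C[C@H](O)C(=C)CCC=C(C)C)c1OCOC | intermediate
20 | 1-[(2R)-4,6-bis(methoxymethoxy)-2-(6-methylhepta-1,5-dien-2-yl)-2,3-dihydro-1-benzofuran-5-yl]ethan-1-one | C=C(CCC=C(C)C)[C@H]1Cc2c(OCOC)c(C(C)=O)c(OCOC)cc2O1 | intermediate
21 | 1-[(2R)-4,6-dihydroxy-2-(6-methylhepta-1,5-dien-2-yl)-2,3-dihydro-1-benzofuran-5-yl]ethan-1-one | C=C(CCC=C(C)C)[C@H]1Cc2c(O)c(C(C)=O)c(O)cc2O1 | intermediate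
22 | N,N-dimethylmethaniminium iodide (Eschenmoser's salt) | C=[N+](C)C.[I-] | starting material
23 | 3-[(dimethylamino)methyl]-6-ethyl-4-hydroxy-5-methyl-2H-pyran-2-one hydroiodide (not isolated) | CCc1oc(=O)c(C[NH+](C)C)c(O)c1C.[I-] | intermediate
24 | 6-ethyl-5-methyl-3-methylidene-2H-pyran-2,4(3H)-dione (not isolated) | CCC1=C(C)C(=O)C(=C)C(=O)O1 | intermediate
25 | 3-{[(2R)-5-acetyl-4,6-dihydroxy-2-(6-methylhepta-1,5-dien-2-yl)-2,3-dihydro-1-benzofuran-7-yl]methyl}-6-ethyl-4-hydroxy-5-methyl-2H-pyran-2-one | C=C(CCC=C(C)C)[C@H]1Cc2c(O)c(C(C)=O)c(O)c(Cc3c(O)c(C)c(CC)oc3=O)c2O1 | target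

**Totals**

Total step count: 14. Longest linear sequence: 11 steps (steps 3, 4, 5, 6, 7, 9, 10, 11, 12, 13, 14, from 6 to 25). Steps 1–2 and step 8 are side branches.

**Three steps most likely to fail, with fallbacks**

Step 9 (Nozaki–Hiyama–Kishi coupling). The electron-rich arylacetaldehyde 13 is fragile and the reaction depends on CrCl2 quality. The fallback sets out from 16 and comes back to the route at 17. Triflate 16 is stannylated with Me3SnSnMe3, Pd(PPh3)4 (zerovalent palladium) and LiCl in THF at 60 °C to trimethyl(6-methylhepta-1,5-dien-2-yl)stannane F1. Tin–lithium exchange with MeLi in THF at −78 °C gives (6-methylhepta-1,5-dien-2-yl)lithium F2, which is transmetalated with anhydrous CeCl3 to dichloro(6-methylhepta-1,5-dien-2-yl)cerium F3. This weakly basic reagent adds to aldehyde 13 at −78 °C much faster than to the hindered di-ortho-substituted aryl ketone and gives 17 after a cold quench.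

Step 12 (Mitsunobu ring closure). At a secondary allylic carbinol, SN2′ attack, elimination to a diene or partial ionisation could lower yield or ee. The fallback sets out from 18 and comes back to the route at 20, leaving out 19. Alcohol 18 is mesylated with Ms2O and Et3N in CH2Cl2 at −30 °C to 1-{4-(tert-butyldimethylsilyloxy)-3-[(2S)-2-(methanesulfonyloxy)-7-methyl-3-methylideneoct-6-en-1-yl]-2,6-bis(methoxymethoxy)phenyl}ethan-1-one F4, used cold and crude. Bu4NF in THF (−20 °C to 0 °C) then removes the silyl group, and the phenoxide displaces the mesylate intramolecularly (Williamson closure, 5-exo-tet, inversion) to give 20.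

Step 14 (methylene-bridge coupling). The methylidene pyrandione 24 can be trapped by a second pyranone to give the symmetrical bis-pyranone, and C7 of 21 is less nucleophilic than in a free phloroglucinol. The fallback reverses the polarity; it sets out from 21 and comes back to the route at 25. Phenol 21 is aminomethylated at C7 with 22 in CH2Cl2 at rt to 1-[(2R)-7-[(dimethylamino)methyl]-4,6-dihydroxy-2-(6-methylhepta-1,5-dien-2-yl)-2,3-dihydro-1-benzofuran-5-yl]ethan-1-one hydroiodide F5. Heating F5 with pyranone 5 in 1,4-dioxane at 90 °C expels dimethylamine to give the ortho-quinone methide (2R)-5-acetyl-4-hydroxy-7-methylidene-2-(6-methylhepta-1,5-dien-2-yl)-2,3-dihydro-1-benzofuran-6(7H)-one F6, which C3 of the pyranone traps in a Michael addition to give 25.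

**Further compounds**

F1 | step 9 | trimethyl(6-methylhepta-1,5-dien-2-yl)stannane | C=C(CCC=C(C)C)[Sn](C)(C)C
F2 | step 9 | (6-methylhepta-1,5-dien-2-yl)lithium | [Li]C(=C)CCC=C(C)C
F3 | step 9 | dichloro(6-methylhepta-1,5-dien-2-yl)cerium | Cl[Ce](Cl)C(=C)CCC=C(C)C
F4 | step 12 | 1-{4-(tert-butyldimethylsilyloxy)-3-[(2S)-2-(methanesulfonyloxy)-7-methyl-3-methylideneoct-6-en-1-yl]-2,6-bis(methoxymethoxy)phenyl}ethan-1-one | CC(=O)c1c(OCOC)cc(O[Si](C)(C)C(C)(C)C)c(C[C@H](OS(C)(=O)=O)C(=C)CCC=C(C)C)c1OCOC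
F5 | step 14 | 1-[(2R)-7-[(dimethylamino)methyl]-4,6-dihydroxy-2-(6-methylhepta-1,5-dien-2-yl)-2,3-dihydro-1-benzofuran-5-yl]ethan-1-one hydroiodide | C=C(CCC=C(C)C)[C@H]1Cc2c(O)c(C(C)=O)c(O)c(C[NH+](C)C)c2O1.[I-]
F6 | step 14 | (2R)-5-acetyl-4-hydroxy-7-methylidene-2-(6-methylhepta-1,5-dien-2-yl)-2,3-dihydro-1-benzofuran-6(7H)-one | C=C1C(=O)C(C(C)=O)=C(O)C2=C1O[C@@H](C(=C)CCC=C(C)C)C2
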